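## Structural features

The target is a germacranolide: a ten-membered carbocycle (C1–C10) fused across C6–C7 to an α-methylene-γ-butyrolactone (O6–C12(=O)–C11(=C13)–C7). Both ring alkenes are trisubstituted and cis within the ring: C1=C10 carries the C14 aldehyde on C10, and C4=C5 carries the C15 hydroxymethyl group on C4. Each is E by the sequence rule, because C14 and C15 outrank the ring carbons. The stereocentres C6 (R), C7 (S) and C8 (S) are contiguous. H6 and H7 are cis (cis-fused lactone), and the C8 oxygen, esterified by 3-methylbutanoic acid, is anti to the C11 arm and syn to O6 when C5–C8 is drawn as a zigzag. Fragile groups are the conjugated aldehyde, the methylene lactone (a Michael acceptor), the allylic C–O bonds at C6 and C15, and the enolisable C8 ester. In open-chain relatives C12 is γ to both O6 and O8, so a wrong lactone can form whenever one of these oxygens is free. The real difficulty is to close a strained cis,cis-cyclodecadiene while fixing C6 against the facial bias of the C7/C8 array, and to hold C6, C12 and C14 at three different oxidation levels without cross-reaction. The key step exploits the fact that C6 is an allylic carbinol carbon bonded to C5 of the cis C4=C5 bond. An alkenylmetal at C5 can add to a C6 aldehyde with the alkene geometry preserved, so the C5–C6 bond, the ring and the C6 stereocentre arise together.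

## Logic of the disconnections

37 from 36: the O15–Si bond and the two C14–OMe bonds are cut; no skeletal bond is touched. The free enal, the allylic alcohol and the methylene lactone are the least robust combination, so they should coexist only in the last flask. The gain is that C14 and C15 stay inert through all carbon–carbon bond formation. The demand is one mild aqueous acid treatment that spares the C8 ester, the lactone and both ring alkenes.

36 from 34 and 35, then 34 from 33: the O8–acyl bond and then the O8–benzyl bond are cut. An enolisable ester at C8 would not survive the strong-base steps, so O8 carries an oxidatively removable benzyl-type ether, orthogonal to the silyl ether and the acetal. The acyl group then comes from a commercial acid chloride. The acylation has to be faster than migration of the lactone to O8.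

33 from 29 and 30: the C11=C13 bond is cut. The methylene lactone is a Michael acceptor and is therefore made after the ring. The gain is a lactone whose only enolisable position is C11. The forward step must give clean mono-aminomethylation and elimination.

29 from 28: the O6–C12 bond is cut. With O6 cis to the C11 arm, five-ring closure onto a methyl ester needs only mild acid. The gain is an open ester arm during ring formation. The demand is that C6 has the correct configuration beforehand.

28 from 27 (the strategic cut): the C5–C6 bond is cut. C6 is an allylic carbinol on C5, and an alkenyl iodide–aldehyde coupling tolerates the ester, acetal and ethers. The ring and the C6 stereocentre disappear, leaving an open chain with only C7 and C8 as stereocentres. The forward step must close a ten-membered ring at high dilution and deliver C5 to the Re face of the aldehyde under ligand control. The structures of 27 and 28 were checked centre by centre against the target and needed no correction. The constitution of 27 is kept; what is improved is the way it is reached (next paragraphs).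

27 from 26, 24, 22 and 21: no skeletal bond is cut; the oxidation levels of C6 and C12 are adjusted. The C12 carboxyl is traced to a vinyl group (C11=C12), and the C6 aldehyde to a triethylsilyl ether that is oxidised directly. The reason is that a C12 ester would lactonise onto a free O6 or O8 and would not survive the hydride step at C14. The gain is an arm that is inert to base and hydride. The demand is hydroboration of the monosubstituted alkene only, and oxidations that spare the acetal.

21 from 20, 19 and 18: the C14 acetal C–O bonds, the C14–H bonds and the benzylic C–O6 bond of the arylidene acetal are traced back. C14 must be a protected aldehyde before ring closure, because a free enal would compete for the alkenylchromium. One hydride step reduces the C14 ester and turns the cyclic acetal into the O8 ether plus the free C6 alcohol. The gain is three protecting-group changes in one operation. The demand is regioselective acetal opening and oxidation of the allylic alcohol only.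

18 from 16, and 16 from 15 and 7: the C1=C10 bond is cut near the middle of the chain. This gives two fragments of similar size, and the required geometry (C2 trans to C14) is the thermodynamically preferred one of an α-alkyl enoate. The demand is an E-selective elimination, with the C14 ester as the only enolisable carbonyl present.

15 from 14, and 14 from 12 and 13: the C7–C11 bond is cut (and the acetal C–O bonds). Opening an epoxide at C7 with inversion gives the anti relation between O8 and the C11 arm. Both stereocentres are thus traced to one epoxide. The nucleophile must attack C7 and not C8.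

12 from 11, 10, and then 8 and 9: the epoxide C–O bonds at C7 and C8 and then the C7=C8 bond are cut. Catalytic asymmetric epoxidation of an E allylic alcohol sets the absolute configuration, and a stabilised ylide gives the E alkene. The demand is a geometrically pure alkene. The tert-butyl ester at C14 is chosen so that O8 cannot lactonise onto it.

7 from 6, 5, 4, and then 1 and 2: the C5–I bond (from C5–Si) and the C3–C4 bond are cut. Anti addition across a silyl alkyne fixes the geometry that places C5 cis to C3. The demand is regio- and stereoselective carbomagnesiation and iododesilylation with retention.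

## Other disconnections considered

Alternative 1: The cut is the bisallylic C2–C3 single bond. In the forward step the sulfonyl-stabilised C3 carbanion of the open-chain bromo sulfone A1 (lithium amide base) would displace the primary allylic bromide at C2 and give the cyclic sulfone A2.
- In its favour: no lasting stereocentre is made at ring closure, and C6, C7 and C8 are all set beforehand in ordinary acyclic and five-ring chemistry. On the C6 problem this is better than the chosen plan. Sulfone carbanion alkylation tolerates most groups, and on pre-organisation by two cis alkenes it is the equal of the chosen plan.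
- Against it here: the allyl sulfone anion can react at its α or γ carbon and the bromide by direct or allylic displacement, so several constitutional outcomes compete. The sulfone must then be removed reductively next to the C4=C5 bond and the allylic C15 ether, which risks alkene migration or loss of geometry. The lactone is carried as a lactol ether and must be re-oxidised late.
- Step economy: ring closure, desulfonylation and lactol oxidation replace ring closure, lactonisation and methylenation, so the endgame is about equal. The fully substituted lactol precursor should take longer to assemble.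

Alternative 2: The cut is C7–C8. CrCl2 would convert the bromomethyl enoate A3 into an allylchromium species that adds through C7 to the C8 aldehyde and gives the carbinol A4.
- In its favour: one step forms the ring, two stereocentres and the C11=C13 methylene. No separate methylenation and no benzyl ether at O8 are needed, because O8 emerges free and could be acylated at once. On endgame length this is better than the chosen plan. No nickel co-catalyst is needed, and on tolerance of esters and acetals it is the equal of the chosen plan.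
- Against it here: C7 and C8 would have to be relayed from C6 through a medium-ring transition state with no reagent control, and the open-chain preference of γ-substituted allylchromium reagents does not obviously match the required array. The C8 aldehyde is β,γ-unsaturated and can slip into conjugation. The free O8 can lactonise onto C12 in competition with O6.
- Comparison: the chosen plan sets C7 and C8 early under reagent control and leaves one centre for the ring closure. The alternative is shorter but stakes two centres on one uncontrolled event.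

Alternative 3: The cut is the C1=C10 double bond. The anion of the phosphonoacetate A5 would add to the C1 aldehyde and eliminate phosphate to give the cyclic enoate A6, with the C6–C8 triad taken from a sugar.
- In its favour: absolute and relative configuration come from the chiral pool, which is more secure than a ligand-controlled addition. No stereocentre is formed at ring closure. The olefination is robust and on functional-group tolerance the equal of the Ni/Cr coupling. The required enoate geometry is the thermodynamically preferred one.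
- Against it here: ten-membered rings are at the unfavourable end for intramolecular olefination, and dimerisation is the expected competitor. C14 arrives as an ester, so the lactone must be masked as a lactol ether, C14 reduced and re-oxidised, and the lactol oxidised back. Sugar-derived triads need several deoxygenation and chain-extension steps.
- Comparison: the chosen plan has C14 at the aldehyde level before closure and is better on redox economy. On reliability of the closure the two are roughly equal. On stereochemical security the alternative is better.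

Key step: step 19

Remark: the oxazoline sulfonamide ligand, from valinol, is defined as the antipode that sends the alkenyl group to the Re face of the C6 aldehyde; a trial addition shows which one this is.

Step 1
Reactants: 1 2-(2-bromoethyl)-1,3-dioxolane; 2 3-(trimethylsilyl)prop-2-yn-1-ol
Product: 4 (E)-2-[2-(1,3-dioxolan-2-yl)ethyl]-3-(trimethylsilyl)prop-2-en-1-ol, via Grignard reagent 3 (not isolated)
Conditions: 1, Mg, THF, 25–30 °C; then 2, CuI (10 mol%), THF, −10 °C → rt; aq NH4Cl
Reagents that add atoms: none
Why: Copper-catalysed, alkoxide-directed anti-carbomagnesiation of a propargylic alcohol: the alkyl group adds to the alkyne carbon next to CH2O and magnesium ends on the silyl-bearing carbon cis to the alkoxide (five-membered chelate, α-silyl stabilisation), so protonation leaves SiMe3 cis to the new C3–C4 bond. This fixes the C4=C5 geometry; the reagent is kept at or below room temperature because it is thermally labile.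

Step 2
Reactants: 4 (E)-2-[2-(1,3-dioxolan-2-yl)ethyl]-3-(trimethylsilyl)prop-2-en-1-ol
Product: 5 (E)-2-[2-(1,3-dioxolan-2-yl)ethyl]-3-iodoprop-2-en-1-ol
Conditions: N-iodosuccinimide, 2,6-lutidine, (CF3)2CHOH, 0 °C
Reagents that add atoms: N-iodosuccinimide, O=C1CCC(=O)N1I
Why: Ipso-iododesilylation of a vinylsilane (electrophilic attack to a β-silyl cation, then loss of silicon) should proceed with retention, so iodine ends cis to the C3 chain; the lutidine buffer protects the dioxolane.

Step 3
Reactants: 5 (E)-2-[2-(1,3-dioxolan-2-yl)ethyl]-3-iodoprop-2-en-1-ol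
Product: 6 tert-butyl{[(E)-2-[2-(1,3-dioxolan-2-yl)ethyl]-3-iodoprop-2-en-1-yl]oxy}dimethylsilane
Conditions: t-BuMe2SiCl, imidazole, CH2Cl2, 0 °C → rt
Reagents that add atoms: tert-butyl(chloro)dimethylsilane, CC(C)(C)[Si](C)(C)Cl
Why: Standard silylation of a primary allylic alcohol; this ether is later removed together with the acetal in the last step.

Step 4
Reactants: 6 tert-butyl{[(E)-2-[2-(1,3-dioxolan-2-yl)ethyl]-3-iodoprop-2-en-1-yl]oxy}dimethylsilane
Product: 7 (E)-4-{[(tert-butyldimethylsilyl)oxy]methyl}-5-iodopent-4-enal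
Conditions: pyridinium p-toluenesulfonate (cat.), acetone–H2O, 55 °C
Reagents that add atoms: water, O
Why: Acid-catalysed acetal hydrolysis in wet acetone; the pyridinium salt is mild enough to leave a primary silyl ether in an aprotic medium.

Step 5
Reactants: 8 tert-butyl 4-oxobutanoate; 9 (triphenylphosphoranylidene)acetaldehyde
Product: 10 tert-butyl (E)-6-oxohex-4-enoate
Conditions: PhMe, 70 °C
Reagents that add atoms: none
Why: Wittig reaction of a stabilised ylide should give the E enal (C7=C8); a slight excess of 8 limits a second homologation.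

Step 6
Reactants: 10 tert-butyl (E)-6-oxohex-4-enoate
Product: 11 tert-butyl (E)-6-hydroxyhex-4-enoate
Conditions: NaBH4, CeCl3·7H2O, MeOH, −40 °C
Reagents that add atoms: none
Why: Luche 1,2-reduction of the enal; the tert-butyl ester is not touched.

Step 7
Reactants: 11 tert-butyl (E)-6-hydroxyhex-4-enoate
Product: 12 tert-butyl 3-[(2S,3S)-3-(hydroxymethyl)oxiran-2-yl]propanoate
Conditions: Ti(OCHMe2)4 (10 mol%), L-(+)-diisopropyl tartrate (12 mol%), t-BuOOH, 4 Å molecular sieves, CH2Cl2, −20 °C
Reagents that add atoms: tert-butyl hydroperoxide, CC(C)(C)OO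
Why: Sharpless asymmetric epoxidation of an E allylic alcohol; the L-(+)-tartrate should give the (2S,3S) epoxide, which fixes C8 and, after inversion in step 8, C7.

Step 8
Reactants: 12 tert-butyl 3-[(2S,3S)-3-(hydroxymethyl)oxiran-2-yl]propanoate; 13 ethenylmagnesium bromide
Product: 14 tert-butyl (4S,5R)-5-ethenyl-4,6-dihydroxyhexanoate
Conditions: 13 (5 equiv), CuI (0.5 equiv), THF–Et2O, −30 → −15 °C; aq NH4Cl
Reagents that add atoms: none
Why: Copper-mediated opening of a 2,3-epoxy alcohol at the carbon next to the hydroxymethyl group (C7) with inversion gives the anti 2-vinyl-1,3-diol; C8 keeps its configuration. The hindered ester should resist both the Grignard reagent and lactonisation at this temperature.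

Step 9
Reactants: 14 tert-butyl (4S,5R)-5-ethenyl-4,6-dihydroxyhexanoate
Product: 15 tert-butyl 3-[(2R,4S,5R)-5-ethenyl-2-(4-methoxyphenyl)-1,3-dioxan-4-yl]propanoate
Conditions: 4-MeOC6H4CH(OMe)2, pyridinium p-toluenesulfonate (cat.), CH2Cl2, rt
Reagents that add atoms: 4-methoxybenzaldehyde dimethyl acetal, COc1ccc(C(OC)OC)cc1
Why: Thermodynamic acetalisation of the 1,3-diol; the all-equatorial chair places the aryl group cis to the C8 side chain, which defines the acetal centre.

Step 10
Reactants: 15 tert-butyl 3-[(2R,4S,5R)-5-ethenyl-2-(4-methoxyphenyl)-1,3-dioxan-4-yl]propanoate; 7 (E)-4-{[(tert-butyldimethylsilyl)oxy]methyl}-5-iodopent-4-enal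
Product: 16 tert-butyl (6E)-6-{[(tert-butyldimethylsilyl)oxy]methyl}-2-{[(2R,4S,5R)-5-ethenyl-2-(4-methoxyphenyl)-1,3-dioxan-4-yl]methyl}-3-hydroxy-7-iodohept-6-enoate (mixture of C2/C3 diastereomers)
Conditions: LiN(CHMe2)2, THF, −78 °C; then 7, −78 °C; aq NH4Cl
Reagents that add atoms: none
Why: Aldol addition of the ester lithium enolate (C10) to the C1 aldehyde; the ester is the only enolisable carbonyl in 15, and the two new centres are removed in step 11.

Step 11
Reactants: 16 tert-butyl (6E)-6-{[(tert-butyldimethylsilyl)oxy]methyl}-2-{[(2R,4S,5R)-5-ethenyl-2-(4-methoxyphenyl)-1,3-dioxan-4-yl]methyl}-3-hydroxy-7-iodohept-6-enoate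
Product: 18 tert-butyl (2E,6E)-6-{[(tert-butyldimethylsilyl)oxy]methyl}-2-{[(2R,4S,5R)-5-ethenyl-2-(4-methoxyphenyl)-1,3-dioxan-4-yl]methyl}-7-iodohepta-2,6-dienoate, via mesylate 17 (not isolated)
Conditions: MeSO2Cl, Et3N, CH2Cl2, 0 °C; then 1,8-diazabicyclo[5.4.0]undec-7-ene, rt
Reagents that add atoms: none
Why: Mesylation followed by E1cB elimination through the ester enolate should favour the more stable E enoate (C2 trans to the ester), which is the C1=C10 geometry of the target.

Step 12
Reactants: 18 tert-butyl (2E,6E)-6-{[(tert-butyldimethylsilyl)oxy]methyl}-2-{[(2R,4S,5R)-5-ethenyl-2-(4-methoxyphenyl)-1,3-dioxan-4-yl]methyl}-7-iodohepta-2,6-dienoate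
Product: 19 (2R,3S,5E,9E)-9-{[(tert-butyldimethylsilyl)oxy]methyl}-2-ethenyl-5-(hydroxymethyl)-10-iodo-3-[(4-methoxyphenyl)methoxy]deca-5,9-dien-1-ol
Conditions: i-Bu2AlH (6 equiv), CH2Cl2, −78 → 0 °C; aq KNaC4H4O6
Reagents that add atoms: none
Why: The aluminium hydride reduces the enoate to the allylic alcohol (C14) and opens the arylidene acetal reductively: aluminium binds the less hindered primary oxygen (O6), so the 4-methoxybenzyl group stays on the secondary O8. Alkenyl iodides and silyl ethers are inert under these conditions.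

Step 13
Reactants: 19 (2R,3S,5E,9E)-9-{[(tert-butyldimethylsilyl)oxy]methyl}-2-ethenyl-5-(hydroxymethyl)-10-iodo-3-[(4-methoxyphenyl)methoxy]deca-5,9-dien-1-ol
Product: 20 (2E,6E)-6-{[(tert-butyldimethylsilyl)oxy]methyl}-2-{(2S,3R)-3-(hydroxymethyl)-2-[(4-methoxyphenyl)methoxy]pent-4-en-1-yl}-7-iodohepta-2,6-dienal
Conditions: MnO2, CH2Cl2, rt
Reagents that add atoms: none
Why: Manganese dioxide oxidises only the allylic primary alcohol (C14); the saturated C6 alcohol is left.

Step 14
Reactants: 20 (2E,6E)-6-{[(tert-butyldimethylsilyl)oxy]methyl}-2-{(2S,3R)-3-(hydroxymethyl)-2-[(4-methoxyphenyl)methoxy]pent-4-en-1-yl}-7-iodohepta-2,6-dienal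
Product: 21 (2R,3S,5E,9E)-9-{[(tert-butyldimethylsilyl)oxy]methyl}-5-(dimethoxymethyl)-2-ethenyl-10-iodo-3-[(4-methoxyphenyl)methoxy]deca-5,9-dien-1-ol
Conditions: HC(OMe)3, MeOH, pyridinium p-toluenesulfonate (cat.), 0 °C; Et3N
Reagents that add atoms: trimethyl orthoformate, COC(OC)OC; methanol, CO
Why: Acid-catalysed acetalisation driven by the orthoformate; the short cold treatment should spare the silyl ether, and the acetal keeps C14 away from the alkenylchromium in step 19.

Step 15
Reactants: 21 (2R,3S,5E,9E)-9-{[(tert-butyldimethylsilyl)oxy]methyl}-5-(dimethoxymethyl)-2-ethenyl-10-iodo-3-[(4-methoxyphenyl)methoxy]deca-5,9-dien-1-ol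
Product: 22 {[(2R,3S,5E,9E)-9-{[(tert-butyldimethylsilyl)oxy]methyl}-5-(dimethoxymethyl)-2-ethenyl-10-iodo-3-[(4-methoxyphenyl)methoxy]deca-5,9-dien-1-yl]oxy}triethylsilane
Conditions: Et3SiCl, imidazole, CH2Cl2, 0 °C
Reagents that add atoms: chlorotriethylsilane, CC[Si](CC)(CC)Cl
Why: Silylation of the primary C6 alcohol with a group that the Swern reagent can later convert directly into the aldehyde.

Step 16
Reactants: 22 {[(2R,3S,5E,9E)-9-{[(tert-butyldimethylsilyl)oxy]methyl}-5-(dimethoxymethyl)-2-ethenyl-10-iodo-3-[(4-methoxyphenyl)methoxy]deca-5,9-dien-1-yl]oxy}triethylsilane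
Product: 24 (3R,4S,6E,10E)-10-{[(tert-butyldimethylsilyl)oxy]methyl}-6-(dimethoxymethyl)-11-iodo-4-[(4-methoxyphenyl)methoxy]-3-{[(triethylsilyl)oxy]methyl}undeca-6,10-dien-1-ol, via alkylborane 23 (not isolated)
Conditions: 9-borabicyclo[3.3.1]nonane, THF, 0 °C → rt; then NaOH, H2O2, 0 °C
Reagents that add atoms: hydrogen peroxide, OO
Why: Hydroboration–oxidation; the bulky borane should add only to the monosubstituted alkene (anti-Markovnikov, giving C12–OH) and leave the trisubstituted alkene and the alkenyl iodide.

Step 17
Reactants: 24 (3R,4S,6E,10E)-10-{[(tert-butyldimethylsilyl)oxy]methyl}-6-(dimethoxymethyl)-11-iodo-4-[(4-methoxyphenyl)methoxy]-3-{[(triethylsilyl)oxy]methyl}undeca-6,10-dien-1-ol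
Product: 26 methyl (3R,4S,6E,10E)-10-{[(tert-butyldimethylsilyl)oxy]methyl}-6-(dimethoxymethyl)-11-iodo-4-[(4-methoxyphenyl)methoxy]-3-{[(triethylsilyl)oxy]methyl}undeca-6,10-dienoate, via carboxylic acid 25 (not isolated)
Conditions: TEMPO (cat.), PhI(OAc)2, MeCN–pH 7 buffer, rt; then Me3SiCHN2, PhMe–MeOH, 0 °C
Reagents that add atoms: water, O; trimethylsilyldiazomethane, C[Si](C)(C)C=[N+]=[N-]
Why: Oxoammonium-mediated oxidation of the primary alcohol through the aldehyde hydrate to the acid, then methylation with the diazomethane equivalent; the buffer protects the acetal and the triethylsilyl ether. The ester arm appears only now, with O8 capped and O6 silylated, so no lactone can form.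

Step 18
Reactants: 26 methyl (3R,4S,6E,10E)-10-{[(tert-butyldimethylsilyl)oxy]methyl}-6-(dimethoxymethyl)-11-iodo-4-[(4-methoxyphenyl)methoxy]-3-{[(triethylsilyl)oxy]methyl}undeca-6,10-dienoate
Product: 27 methyl (3S,4S,6E,10E)-10-{[(tert-butyldimethylsilyl)oxy]methyl}-6-(dimethoxymethyl)-3-formyl-11-iodo-4-[(4-methoxyphenyl)methoxy]undeca-6,10-dienoate
Conditions: (COCl)2, DMSO, CH2Cl2, −78 → −40 °C; then Et3N, −78 → 0 °C
Reagents that add atoms: none
Why: Swern conditions convert a primary triethylsilyl ether directly into the aldehyde (chloride removes silicon at the sulfonium stage), while the tert-butyldimethylsilyl ether is inert. The free γ-hydroxy ester is never formed, and 27 is used at once to avoid epimerisation at C7 or loss of the C8 ether.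

Step 19
Reactants: 27 methyl (3S,4S,6E,10E)-10-{[(tert-butyldimethylsilyl)oxy]methyl}-6-(dimethoxymethyl)-3-formyl-11-iodo-4-[(4-methoxyphenyl)methoxy]undeca-6,10-dienoate
Product: 28 methyl 2-[(1R,2R,3E,7E,10S)-4-{[(tert-butyldimethylsilyl)oxy]methyl}-8-(dimethoxymethyl)-2-hydroxy-10-[(4-methoxyphenyl)methoxy]cyclodeca-3,7-dien-1-yl]acetate
Conditions: CrCl2 (6 equiv), N-[2-(4-isopropyl-4,5-dihydrooxazol-2-yl)-6-methylphenyl]methanesulfonamide (6.6 equiv; ligand antipode chosen to give 28), Et3N, THF, rt; NiCl2 (10 mol%); 27 added slowly to 2 mM, rt; aq sodium serinate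
Reagents that add atoms: none
Why: Zerovalent nickel, formed from NiCl2 by CrCl2, inserts into the C5–I bond with retention, transmetalation gives a trivalent alkenylchromium species, and this adds to the C6 aldehyde (Nozaki–Hiyama–Kishi reaction). The closest known reaction type is the Ni/Cr alkenyl iodide–aldehyde macrocyclisation, including its asymmetric form with chiral sulfonamide ligands on chromium. The ten-membered carbocycle closes in a 10-exo-trig mode by attack of C5 on the exocyclic C6 carbonyl. C6 is the only new stereocentre and is set by the chiral ligand on chromium, which must deliver C5 to the Re face of the aldehyde to give 6R (O6 cis to the C11 arm), against the Felkin–Anh and 1,3-anti preferences of the α-branched β-alkoxy aldehyde. Chemoselectivity for the aldehyde over the ester, acetal and ethers rests on the low basicity and carbonyl selectivity of the organochromium reagent, which also leaves C7 untouched. The C4=C5 geometry from step 1 is carried unchanged, the two cis trisubstituted alkenes bend the chain so that C5 and C6 can meet, and slow addition at high dilution suppresses intermolecular coupling. Partial lactonisation of the chromium alkoxide onto the methyl ester would be harmless because step 20 completes it.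

Step 20
Reactants: 28 methyl 2-[(1R,2R,3E,7E,10S)-4-{[(tert-butyldimethylsilyl)oxy]methyl}-8-(dimethoxymethyl)-2-hydroxy-10-[(4-methoxyphenyl)methoxy]cyclodeca-3,7-dien-1-yl]acetate
Product: 29 (1(10)E,4E,6R,7S,8S)-15-[(tert-butyldimethylsilyl)oxy]-14,14-dimethoxy-8-[(4-methoxyphenyl)methoxy]-13-norgermacra-1(10),4-dien-12,6-olide
Conditions: pyridinium p-toluenesulfonate (cat.), PhH, rt
Reagents that add atoms: none
Why: Acid-catalysed lactonisation of a γ-hydroxy ester; O6 and the C11 arm are cis, so the five-membered ring should close readily, and the anhydrous medium preserves the acetal.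

Step 21
Reactants: 29 (1(10)E,4E,6R,7S,8S)-15-[(tert-butyldimethylsilyl)oxy]-14,14-dimethoxy-8-[(4-methoxyphenyl)methoxy]-13-norgermacra-1(10),4-dien-12,6-olide; 30 N,N-dimethylmethyleneiminium iodide
Product: 33 (1(10)E,4E,6R,7S,8S)-15-[(tert-butyldimethylsilyl)oxy]-14,14-dimethoxy-8-[(4-methoxyphenyl)methoxy]germacra-1(10),4,11(13)-trien-12,6-olide, via Mannich base 31 (not isolated), via methiodide 32 (not isolated)
Conditions: LiN(CHMe2)2, THF, −78 °C; 30, −78 → 0 °C; then MeI, MeOH, rt; then NaHCO3 (aq), CH2Cl2
Reagents that add atoms: none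
Why: Mannich aminomethylation of the lactone lithium enolate, N-methylation and β-elimination of trimethylamine give the exocyclic methylene; C11 is the only enolisable position and its configuration is lost in the alkene.

Step 22
Reactants: 33 (1(10)E,4E,6R,7S,8S)-15-[(tert-butyldimethylsilyl)oxy]-14,14-dimethoxy-8-[(4-methoxyphenyl)methoxy]germacra-1(10),4,11(13)-trien-12,6-olide
Product: 34 (1(10)E,4E,6R,7S,8S)-15-[(tert-butyldimethylsilyl)oxy]-8-hydroxy-14,14-dimethoxygermacra-1(10),4,11(13)-trien-12,6-olide
Conditions: DDQ, CH2Cl2–pH 7 buffer, 0 °C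
Reagents that add atoms: none
Why: Oxidative cleavage of the 4-methoxybenzyl ether by hydride abstraction and hydrolysis; the buffer limits acetal loss, and premature release of the enal would be harmless at this stage.

Step 23
Reactants: 34 (1(10)E,4E,6R,7S,8S)-15-[(tert-butyldimethylsilyl)oxy]-8-hydroxy-14,14-dimethoxygermacra-1(10),4,11(13)-trien-12,6-olide; 35 3-methylbutanoyl chloride
Product: 36 (1(10)E,4E,6R,7S,8S)-15-[(tert-butyldimethylsilyl)oxy]-14,14-dimethoxy-8-(3-methylbutanoyloxy)germacra-1(10),4,11(13)-trien-12,6-olide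
Conditions: 35, pyridine, 4-(dimethylamino)pyridine (cat.), CH2Cl2, 0 °C → rt
Reagents that add atoms: none
Why: Nucleophile-catalysed acylation of the secondary alcohol; the mild base should not move the lactone from O6 to O8.

Step 24
Reactants: 36 (1(10)E,4E,6R,7S,8S)-15-[(tert-butyldimethylsilyl)oxy]-14,14-dimethoxy-8-(3-methylbutanoyloxy)germacra-1(10),4,11(13)-trien-12,6-olide
Product: 37 (1(10)E,4E,6R,7S,8S)-15-hydroxy-8-(3-methylbutanoyloxy)-14-oxogermacra-1(10),4,11(13)-trien-12,6-olide
Conditions: AcOH–THF–H2O (3:1:1), rt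
Reagents that add atoms: water, O
Why: Mild aqueous acid hydrolyses the enal dimethyl acetal and the primary allylic silyl ether in one operation and leaves the ester, the lactone and the stereocentres alone.

## Compound list

1 | 2-(2-bromoethyl)-1,3-dioxolane | BrCCC1OCCO1 | starting material
2 | 3-(trimethylsilyl)prop-2-yn-1-ol | C[Si](C)(C)C#CCO | starting material
3 | [2-(1,3-dioxolan-2-yl)ethyl]magnesium bromide | Br[Mg]CCC1OCCO1 | intermediate (not isolated)
4 | (E)-2-[2-(1,3-dioxolan-2-yl)ethyl]-3-(trimethylsilyl)prop-2-en-1-ol | C[Si](C)(C)/C=C(/CO)CCC1OCCO1 | intermediate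
5 | (E)-2-[2-(1,3-dioxolan-2-yl)ethyl]-3-iodoprop-2-en-1-ol | I/C=C(/CO)CCC1OCCO1 | intermediate
6 | tert-butyl{[(E)-2-[2-(1,3-dioxolan-2-yl)ethyl]-3-iodoprop-2-en-1-yl]oxy}dimethylsilane | I/C=C(/CO[Si](C)(C)C(C)(C)C)CCC1OCCO1 | intermediate
7 | (E)-4-{[(tert-butyldimethylsilyl)oxy]methyl}-5-iodopent-4-enal | I/C=C(/CO[Si](C)(C)C(C)(C)C)CCC=O | intermediate
8 | tert-butyl 4-oxobutanoate | CC(C)(C)OC(=O)CCC=O | starting material
9 | (triphenylphosphoranylidene)acetaldehyde | O=CC=P(c1ccccc1)(c1ccccc1)c1ccccc1 | starting material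
10 | tert-butyl (E)-6-oxohex-4-enoate | CC(C)(C)OC(=O)CC/C=C/C=O | intermediate
11 | tert-butyl (E)-6-hydroxyhex-4-enoate | CC(C)(C)OC(=O)CC/C=C/CO | intermediate
12 | tert-butyl 3-[(2S,3S)-3-(hydroxymethyl)oxiran-2-yl]propanoate | CC(C)(C)OC(=O)CC[C@@H]1O[C@H]1CO | intermediate
13 | ethenylmagnesium bromide | C=C[Mg]Br | starting material
14 | tert-butyl (4S,5R)-5-ethenyl-4,6-dihydroxyhexanoate | CC(C)(C)OC(=O)CC[C@H](O)[C@H](C=C)CO | intermediate
15 | tert-butyl 3-[(2R,4S,5R)-5-ethenyl-2-(4-methoxyphenyl)-1,3-dioxan-4-yl]propanoate | CC(C)(C)OC(=O)CC[C@@H]1O[C@H](c2ccc(OC)cc2)OC[C@H]1C=C | intermediate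
16 | tert-butyl (6E)-6-{[(tert-butyldimethylsilyl)oxy]methyl}-2-{[(2R,4S,5R)-5-ethenyl-2-(4-methoxyphenyl)-1,3-dioxan-4-yl]methyl}-3-hydroxy-7-iodohept-6-enoate (mixture at C2 and C3) | I/C=C(/CO[Si](C)(C)C(C)(C)C)CCC(O)C(C(=O)OC(C)(C)C)C[C@@H]1O[C@H](c2ccc(OC)cc2)OC[C@H]1C=C | intermediate
17 | 3-O-methanesulfonate of 16 | I/C=C(/CO[Si](C)(C)C(C)(C)C)CCC(OS(C)(=O)=O)C(C(=O)OC(C)(C)C)C[C@@H]1O[C@H](c2ccc(OC)cc2)OC[C@H]1C=C | intermediate (not isolated)
18 | tert-butyl (2E,6E)-6-{[(tert-butyldimethylsilyl)oxy]methyl}-2-{[(2R,4S,5R)-5-ethenyl-2-(4-methoxyphenyl)-1,3-dioxan-4-yl]methyl}-7-iodohepta-2,6-dienoate | I/C=C(/CO[Si](C)(C)C(C)(C)C)CC/C=C(/C(=O)OC(C)(C)C)C[C@@H]1O[C@H](c2ccc(OC)cc2)OC[C@H]1C=C | intermediate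
19 | (2R,3S,5E,9E)-9-{[(tert-butyldimethylsilyl)oxy]methyl}-2-ethenyl-5-(hydroxymethyl)-10-iodo-3-[(4-methoxyphenyl)methoxy]deca-5,9-dien-1-ol | I/C=C(/CO[Si](C)(C)C(C)(C)C)CC/C=C(/CO)C[C@H](OCc1ccc(OC)cc1)[C@H](C=C)CO | intermediate
20 | (2E,6E)-6-{[(tert-butyldimethylsilyl)oxy]methyl}-2-{(2S,3R)-3-(hydroxymethyl)-2-[(4-methoxyphenyl)methoxy]pent-4-en-1-yl}-7-iodohepta-2,6-dienal | I/C=C(/CO[Si](C)(C)C(C)(C)C)CC/C=C(/C=O)C[C@H](OCc1ccc(OC)cc1)[C@H](C=C)CO | intermediate
21 | (2R,3S,5E,9E)-9-{[(tert-butyldimethylsilyl)oxy]methyl}-5-(dimethoxymethyl)-2-ethenyl-10-iodo-3-[(4-methoxyphenyl)methoxy]deca-5,9-dien-1-ol | I/C=C(/CO[Si](C)(C)C(C)(C)C)CC/C=C(/C(OC)OC)C[C@H](OCc1ccc(OC)cc1)[C@H](C=C)CO | intermediate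
22 | {[(2R,3S,5E,9E)-9-{[(tert-butyldimethylsilyl)oxy]methyl}-5-(dimethoxymethyl)-2-ethenyl-10-iodo-3-[(4-methoxyphenyl)methoxy]deca-5,9-dien-1-yl]oxy}triethylsilane | I/C=C(/CO[Si](C)(C)C(C)(C)C)CC/C=C(/C(OC)OC)C[C@H](OCc1ccc(OC)cc1)[C@H](C=C)CO[Si](CC)(CC)CC | intermediate
23 | 9-[(3R,4S,6E,10E)-10-{[(tert-butyldimethylsilyl)oxy]methyl}-6-(dimethoxymethyl)-11-iodo-4-[(4-methoxyphenyl)methoxy]-3-{[(triethylsilyl)oxy]methyl}undeca-6,10-dien-1-yl]-9-borabicyclo[3.3.1]nonane | I/C=C(/CO[Si](C)(C)C(C)(C)C)CC/C=C(/C(OC)OC)C[C@H](OCc1ccc(OC)cc1)[C@H](CCB1C2CCCC1CCC2)CO[Si](CC)(CC)CC | intermediate (not isolated)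
24 | (3R,4S,6E,10E)-10-{[(tert-butyldimethylsilyl)oxy]methyl}-6-(dimethoxymethyl)-11-iodo-4-[(4-methoxyphenyl)methoxy]-3-{[(triethylsilyl)oxy]methyl}undeca-6,10-dien-1-ol | I/C=C(/CO[Si](C)(C)C(C)(C)C)CC/C=C(/C(OC)OC)C[C@H](OCc1ccc(OC)cc1)[C@H](CCO)CO[Si](CC)(CC)CC | intermediate
25 | (3R,4S,6E,10E)-10-{[(tert-butyldimethylsilyl)oxy]methyl}-6-(dimethoxymethyl)-11-iodo-4-[(4-methoxyphenyl)methoxy]-3-{[(triethylsilyl)oxy]methyl}undeca-6,10-dienoic acid | I/C=C(/CO[Si](C)(C)C(C)(C)C)CC/C=C(/C(OC)OC)C[C@H](OCc1ccc(OC)cc1)[C@H](CC(=O)O)CO[Si](CC)(CC)CC | intermediate (not isolated)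
26 | methyl (3R,4S,6E,10E)-10-{[(tert-butyldimethylsilyl)oxy]methyl}-6-(dimethoxymethyl)-11-iodo-4-[(4-methoxyphenyl)methoxy]-3-{[(triethylsilyl)oxy]methyl}undeca-6,10-dienoate | I/C=C(/CO[Si](C)(C)C(C)(C)C)CC/C=C(/C(OC)OC)C[C@H](OCc1ccc(OC)cc1)[C@H](CC(=O)OC)CO[Si](CC)(CC)CC | intermediate
27 | methyl (3S,4S,6E,10E)-10-{[(tert-butyldimethylsilyl)oxy]methyl}-6-(dimethoxymethyl)-3-formyl-11-iodo-4-[(4-methoxyphenyl)methoxy]undeca-6,10-dienoate | I/C=C(/CO[Si](C)(C)C(C)(C)C)CC/C=C(/C(OC)OC)C[C@H](OCc1ccc(OC)cc1)[C@H](CC(=O)OC)C=O | intermediate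
28 | methyl 2-[(1R,2R,3E,7E,10S)-4-{[(tert-butyldimethylsilyl)oxy]methyl}-8-(dimethoxymethyl)-2-hydroxy-10-[(4-methoxyphenyl)methoxy]cyclodeca-3,7-dien-1-yl]acetate | COC(=O)C[C@@H]1[C@H](O)/C=C(/CO[Si](C)(C)C(C)(C)C)CC/C=C(/C(OC)OC)C[C@@H]1OCc2ccc(OC)cc2 | intermediate
29 | (1(10)E,4E,6R,7S,8S)-15-[(tert-butyldimethylsilyl)oxy]-14,14-dimethoxy-8-[(4-methoxyphenyl)methoxy]-13-norgermacra-1(10),4-dien-12,6-olide | C1C(=O)O[C@@H]2/C=C(/CO[Si](C)(C)C(C)(C)C)CC/C=C(/C(OC)OC)C[C@H](OCc3ccc(OC)cc3)[C@H]12 | intermediate
30 | N,N-dimethylmethyleneiminium iodide | C=[N+](C)C.[I-] | starting material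
31 | (1(10)E,4E,6R,7S,8S,11RS)-15-[(tert-butyldimethylsilyl)oxy]-13-(dimethylamino)-14,14-dimethoxy-8-[(4-methoxyphenyl)methoxy]germacra-1(10),4-dien-12,6-olide | CN(C)CC1C(=O)O[C@@H]2/C=C(/CO[Si](C)(C)C(C)(C)C)CC/C=C(/C(OC)OC)C[C@H](OCc3ccc(OC)cc3)[C@H]12 | intermediate (not isolated)
32 | N-methyl ammonium iodide of 31 (13-trimethylammonio lactone iodide) | C[N+](C)(C)CC1C(=O)O[C@@H]2/C=C(/CO[Si](C)(C)C(C)(C)C)CC/C=C(/C(OC)OC)C[C@H](OCc3ccc(OC)cc3)[C@H]12.[I-] | intermediate (not isolated)
33 | (1(10)E,4E,6R,7S,8S)-15-[(tert-butyldimethylsilyl)oxy]-14,14-dimethoxy-8-[(4-methoxyphenyl)methoxy]germacra-1(10),4,11(13)-trien-12,6-olide | C=C1C(=O)O[C@@H]2/C=C(/CO[Si](C)(C)C(C)(C)C)CC/C=C(/C(OC)OC)C[C@H](OCc3ccc(OC)cc3)[C@H]12 | intermediate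
34 | (1(10)E,4E,6R,7S,8S)-15-[(tert-butyldimethylsilyl)oxy]-8-hydroxy-14,14-dimethoxygermacra-1(10),4,11(13)-trien-12,6-olide | C=C1C(=O)O[C@@H]2/C=C(/CO[Si](C)(C)C(C)(C)C)CC/C=C(/C(OC)OC)C[C@H](O)[C@H]12 | intermediate
35 | 3-methylbutanoyl chloride | CC(C)CC(=O)Cl | starting material
36 | (1(10)E,4E,6R,7S,8S)-15-[(tert-butyldimethylsilyl)oxy]-14,14-dimethoxy-8-(3-methylbutanoyloxy)germacra-1(10),4,11(13)-trien-12,6-olide | C=C1C(=O)O[C@@H]2/C=C(/CO[Si](C)(C)C(C)(C)C)CC/C=C(/C(OC)OC)C[C@H](OC(=O)CC(C)C)[C@H]12 | intermediate
37 | (1(10)E,4E,6R,7S,8S)-15-hydroxy-8-(3-methylbutanoyloxy)-14-oxogermacra-1(10),4,11(13)-trien-12,6-olide (CNP0345200.6) | C=C1C(=O)O[C@@H]2/C=C(/CO)CC/C=C(/C=O)C[C@H](OC(=O)CC(C)C)[C@H]12 | target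

## Step count and least certain steps

Total: 24 steps. Longest linear sequence: 20 steps (steps 5–24, from 8). The C1–C5 fragment 7 takes 4 steps (steps 1–4).

Step 19 (key step). The most likely failure is poor facial selectivity at C6: the chiral chromium ligand has to override the intrinsic preference of the α-branched β-alkoxy aldehyde, and the ring constraint may add a bias of its own. Intermolecular coupling is the second risk. The fallback accepts the substrate-preferred epimer and inverts it. It sets out from 27, which is cyclised with ligand-free CrCl2 and catalytic NiCl2 in DMSO–THF at high dilution to give methyl 2-[(1R,2S,3E,7E,10S)-4-{[(tert-butyldimethylsilyl)oxy]methyl}-8-(dimethoxymethyl)-2-hydroxy-10-[(4-methoxyphenyl)methoxy]cyclodeca-3,7-dien-1-yl]acetate F1. Saponification with LiOH in aqueous THF gives the hydroxy acid 2-[(1R,2S,3E,7E,10S)-4-{[(tert-butyldimethylsilyl)oxy]methyl}-8-(dimethoxymethyl)-2-hydroxy-10-[(4-methoxyphenyl)methoxy]cyclodeca-3,7-dien-1-yl]acetic acid F2. Mitsunobu lactonisation (Ph3P, diisopropyl azodicarboxylate, PhMe) then closes the ring with inversion at C6 and returns to the route at 29. Allylic transposition during the displacement would have to be watched.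

Step 1. The most likely failure is decay of the acetal-bearing Grignard reagent before its addition to the hindered silyl alkyne is complete, so that conversion stalls. The fallback changes the C1 synthon to a thermally robust alkene. It sets out from 2: copper-catalysed addition of but-3-enylmagnesium bromide under the same directing principle, with heating if needed, gives (E)-2-(but-3-en-1-yl)-3-(trimethylsilyl)prop-2-en-1-ol F3. Silylation gives tert-butyl{[(E)-2-(but-3-en-1-yl)-3-(trimethylsilyl)prop-2-en-1-yl]oxy}dimethylsilane F4, which is done before iodination to prevent iodoetherification. Iododesilylation with N-iodosuccinimide gives tert-butyl{[(E)-2-(but-3-en-1-yl)-3-iodoprop-2-en-1-yl]oxy}dimethylsilane F5. Dihydroxylation of the terminal alkene (catalytic OsO4, N-methylmorpholine N-oxide) and NaIO4 cleavage return to the route at 7; the electron-poor iodoalkene should not be dihydroxylated.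

Step 11. The most likely failure is incomplete geometric control in the elimination (some Z enoate, or deconjugation by the amidine base). The fallback replaces aldol–elimination by an olefination. It sets out from 15: C-phosphorylation of the ester enolate (LiN(CHMe2)2, 2.2 equiv, then ClP(O)(OEt)2) gives tert-butyl 2-(diethoxyphosphoryl)-3-[(2R,4S,5R)-5-ethenyl-2-(4-methoxyphenyl)-1,3-dioxan-4-yl]propanoate F6. Horner–Wadsworth–Emmons reaction of F6 with 7 (NaH, THF) returns to the route at 18.

Step 18. The most likely failure is base-induced damage to the product during the amine stage (epimerisation at C7 or β-elimination of the C8 ether), or incomplete desilylation at the sulfonium stage. The fallback separates deprotection from oxidation and avoids amine base. It sets out from 26: buffered HF·pyridine in THF–pyridine at 0 °C removes the triethylsilyl group selectively to give methyl (3R,4S,6E,10E)-10-{[(tert-butyldimethylsilyl)oxy]methyl}-6-(dimethoxymethyl)-3-(hydroxymethyl)-11-iodo-4-[(4-methoxyphenyl)methoxy]undeca-6,10-dienoate F7. F7 is oxidised at once with Dess–Martin periodinane and NaHCO3 and returns to the route at 27. It must not be stored, because it can lactonise.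

## Further compounds

F1 | step 19 | methyl 2-[(1R,2S,3E,7E,10S)-4-{[(tert-butyldimethylsilyl)oxy]methyl}-8-(dimethoxymethyl)-2-hydroxy-10-[(4-methoxyphenyl)methoxy]cyclodeca-3,7-dien-1-yl]acetate | COC(=O)C[C@@H]1[C@@H](O)/C=C(/CO[Si](C)(C)C(C)(C)C)CC/C=C(/C(OC)OC)C[C@@H]1OCc2ccc(OC)cc2
F2 | step 19 | 2-[(1R,2S,3E,7E,10S)-4-{[(tert-butyldimethylsilyl)oxy]methyl}-8-(dimethoxymethyl)-2-hydroxy-10-[(4-methoxyphenyl)methoxy]cyclodeca-3,7-dien-1-yl]acetic acid | OC(=O)C[C@@H]1[C@@H](O)/C=C(/CO[Si](C)(C)C(C)(C)C)CC/C=C(/C(OC)OC)C[C@@H]1OCc2ccc(OC)cc2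
F3 | step 1 | (E)-2-(but-3-en-1-yl)-3-(trimethylsilyl)prop-2-en-1-ol | C[Si](C)(C)/C=C(/CO)CCC=C
F4 | step 1 | tert-butyl{[(E)-2-(but-3-en-1-yl)-3-(trimethylsilyl)prop-2-en-1-yl]oxy}dimethylsilane | C[Si](C)(C)/C=C(/CO[Si](C)(C)C(C)(C)C)CCC=C
F5 | step 1 | tert-butyl{[(E)-2-(but-3-en-1-yl)-3-iodoprop-2-en-1-yl]oxy}dimethylsilane | I/C=C(/CO[Si](C)(C)C(C)(C)C)CCC=C
F6 | step 11 | tert-butyl 2-(diethoxyphosphoryl)-3-[(2R,4S,5R)-5-ethenyl-2-(4-methoxyphenyl)-1,3-dioxan-4-yl]propanoate | CCOP(=O)(OCC)C(C[C@@H]1O[C@H](c2ccc(OC)cc2)OC[C@H]1C=C)C(=O)OC(C)(C)C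
F7 | step 18 | methyl (3R,4S,6E,10E)-10-{[(tert-butyldimethylsilyl)oxy]methyl}-6-(dimethoxymethyl)-3-(hydroxymethyl)-11-iodo-4-[(4-methoxyphenyl)methoxy]undeca-6,10-dienoate | I/C=C(/CO[Si](C)(C)C(C)(C)C)CC/C=C(/C(OC)OC)C[C@H](OCc1ccc(OC)cc1)[C@H](CC(=O)OC)CO
A1 | alternative 1 | open-chain C2 allylic bromide with C3 phenylsulfonyl group and lactol methyl ether ring | BrC/C=C(/C(OC)OC)C[C@H](OCc1ccc(OC)cc1)[C@H]1[C@@H](/C=C(/CO[Si](c2ccccc2)(c2ccccc2)C(C)(C)C)CS(=O)(=O)c2ccccc2)OC(OC)C1=C
A2 | alternative 1 | ten-membered cis,cis-diene with phenylsulfonyl group on C3 | C=C1C(OC)O[C@@H]2/C=C(/CO[Si](c3ccccc3)(c3ccccc3)C(C)(C)C)C(S(=O)(=O)c3ccccc3)C/C=C(/C(OC)OC)C[C@H](OCc3ccc(OC)cc3)[C@H]12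
A3 | alternative 2 | open-chain (Z)-2-(bromomethyl)enoate with C8 aldehyde and C6 triethylsilyl ether | BrC/C(C(=O)OC(C)(C)C)=C\[C@H](O[Si](CC)(CC)CC)/C=C(/COCc1ccc(OC)cc1)CC/C=C(/C(OC)OC)CC=O
A4 | alternative 2 | ten-membered C8 carbinol with 2-propenoate arm on C7 | C=C(C(=O)OC(C)(C)C)[C@@H]1[C@H](O[Si](CC)(CC)CC)/C=C(/COCc2ccc(OC)cc2)CC/C=C(/C(OC)OC)C[C@@H]1O
A5 | alternative 3 | open-chain C1 aldehyde with C10 dimethyl phosphonoacetate and lactol methyl ether ring | O=CCC/C(CO[Si](c1ccccc1)(c1ccccc1)C(C)(C)C)=C\[C@H]1OC(OC)C(=C)[C@H]1[C@@H](OCc1ccc(OC)cc1)CC(C(=O)OC)P(=O)(OC)OC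
A6 | alternative 3 | ten-membered diene with C14 methyl ester | C=C1C(OC)O[C@@H]2/C=C(/CO[Si](c3ccccc3)(c3ccccc3)C(C)(C)C)CC/C=C(/C(=O)OC)C[C@H](OCc3ccc(OC)cc3)[C@H]12
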